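Ask first how much reagent a flask still holds when the clock stops. Alder, cedar, larch and ash share their charges and their time; they differ in temperature.

| flask | starting material | reagent | temperature | remark | time |
|---|---|---|---|---|---|
| gamma | 0.050 M | 0.020 M | 52 °C | run made earlier |  |
| delta | 0.050 M | 0.045 M | 102 °C | run made earlier |  |
| eta | 0.025 M | 0.030 M | 52 °C | run made earlier |  |
| alder | 0.050 M | 0.0300 M | 60 °C |  | 15 h |
| cedar | 0.050 M | 0.0300 M | 120 °C |  | 15 h |
| larch | 0.050 M | 0.0300 M | 90 °C |  | 15 h |
| ash | 0.050 M | 0.0300 M | 30 °C |  | 15 h |

gamma run (percent of the starting material charged): time / h: target / % = 1.00: 1.9; 2.00: 2.1; 5.00: 4.5; 12.0: 8.7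

delta run (percent of the starting material charged): time / min: target / % = 8.00: 13.9; 15.0: 20.7; 40.0: 32.3; 90.0: 39.1

eta run (percent of the starting material charged): time / h: target / % = 1.50: 1.8; 4.00: 7.1; 8.00: 10.2; 12.0: 13.5

(each reading ± 0.5 percentage points)

- what was read earlier has a scatter of 0.5 percentage points, one standard deviation

* the flask that comes out highest in amount of target, in percent of the starting material charged, or "all alike" when all lie within 1.5 percentage points (alder / cedar / larch / ash / all alike)
* target at the end, in percent of the starting material charged, alder
* target at the end, in percent of the starting material charged, cedar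
* target at the end, in percent of the starting material charged, larch
* target at the end, in percent of the starting material charged, ash

Read the rate constant k of the step to target from readings made early in a run, dividing target (as a fraction of starting material) by c(reagent) and by time. Take gamma and eta at their early readings and delta at its first, then join them by the Arrhenius law.

k at 52 °C = 0.521 M⁻¹ h⁻¹

k at 102 °C = 23.2 M⁻¹ h⁻¹

Ea = 77.0 kJ mol⁻¹

Now look at the end of delta. Its last reading holds target equal to a share s of the reagent charged, and the readings do not say where the rest of the reagent went. Delta was still rising, so treat this as a reading and a low one.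

s = 0.434

Hold c(starting material) at its charge, a rough pseudo-first-order view. Reagent then lives for s/(k·c(starting material)), so divide the time by that lifetime:

n = k·c(starting material)·t/s

ash: 0.114

alder: 1.78

larch: 17.7

cedar: 124

Call n the turnover count, the number of reagent lifetimes that fit into the time. My reckoning for target is then s·(c(reagent)/c(starting material))·(1 − exp(−n)). That gives 2.81 % for ash and 21.7 % for alder. Larch and cedar tie at the ceiling of 26.1 %, since both counts are far above one.

The forecast parts from me there: it gives 28 % for larch and 30 % for cedar, between 20 % and 36 %, with 19 % for alder and 2.9 % for ash. It names cedar: “Cedar is slightly favoured over larch.”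

The flasks end at 2.80 % in ash, 19.0 % in alder, 29.3 % in larch and 33.9 % in cedar, the highest.

    starting material + reagent → isomer of the product (k = 0.0308 M⁻¹ min⁻¹, Ea = 68.0 kJ mol⁻¹)
    starting material + reagent → target (k = 0.0206 M⁻¹ min⁻¹, Ea = 80.0 kJ mol⁻¹)
    2 starting material → self-condensation product (k = 5.84 × 10⁻⁵ M⁻¹ min⁻¹, Ea = 86.0 kJ mol⁻¹)
    (constants at 60 °C)

Cedar's count of 124 shows in the flask: reagent stands at 0 % of its charge at 15.0 h. From the start of cedar the step to target uses reagent 1.3 times as fast as the step to isomer of the product, and target ends at 0.564 of the reagent charge. Cedar's neighbour with 0.0075 M of reagent has the same count and ends at 8.47 % of target, which is 0.564 of its reagent charge.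

The numbers in the tables were generated by integration for an exercise, and the scatter is random.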